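Assumption: the target SMILES is read as (5S,6R,7S,8S), that is 5-OH/6-OH trans, 6-OH/7-OH trans and 7-OH/8-OAr cis. Below, Ar = 7-methoxy-4-oxo-2-(2-phenylethyl)-4H-chromen-6-yl and TES = triethylsilyl. Chromone locants (O1, C2, C3, C4, C4a, C5–C8, C8a) are used for the tetrahydro unit throughout, including its open-chain precursors.

## Structural features

The target is an ether-linked dimer of two 2-(2-phenylethyl)chromones. Unit B is an aromatic 7-methoxychromone bound through its C6 oxygen. Unit A is a 5,6,7,8-tetrahydrochromone whose 4-pyranone is fused through C4a=C8a to a fully substituted carbocycle (ring A). Ring A carries four contiguous stereocentres, C5–OH, C6–OH, C7–OH and C8–OAr, with 5,6-trans, 6,7-trans and 7,8-cis relations. The link is a secondary alkyl aryl ether at C8, between the O-bearing sp2 carbon C8a and the C7 carbinol. Its cis relation to O7 is exactly what an anti opening of a 7,8-epoxide by the phenol cannot give. C8–H is vinylogously acidic, so base can epimerise C8 or expel O7 and start aromatisation; the C5–O and C8–O bonds are allylic to the pyranone and acid-labile; both pyranones open with hard nucleophiles. The real difficulty is ring A: four stereocentres in a row ending in the cis ether, on a ring whose two sp2 carbons differ (C8a bears O1, C4a bears the C4 carbonyl).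

The feature the key step exploits is that C4a, C5, C6, C7, C8 and C8a have the substitution and absolute configuration of C1–C6 of D-glucuronic acid. C5–C8 are C2–C5 of the sugar (D-gluco), the ether oxygen is O5, C8a is the carboxyl carbon and C4a is the aldehyde carbon. The missing C4a–C8a bond and the C4 oxygen are what a nitrile oxide at C8a delivers when it adds to a C4a=C4 alkene.

## Logic of the disconnections

27 from 26, and 26 from 24: the three O–Si bonds and the O1–C2 bond of the unit A pyranone are cut. A 4-pyranone is the 6-endo cyclisation product of an enolised 2-alkynoyl ketone, so the ring reduces to a ketone at C8a and a propargylic alcohol at C4. The forward step must oxidise only that alcohol and close through the C8a enol oxygen.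

24 from 23, and 23 from 21 (key): the C4a–C8a bond and the C4–O bond are cut, with nitrogen as a traceless link between C8a and the C4 oxygen. Ring A opens to an acyclic chain with an oxime at C8a and a C4a=C4 alkene. The carbocycle with four stereocentres becomes an open-chain D-gluco derivative in which no stereocentre has to be made. The forward cycloaddition must close a six-membered ring faster than the nitrile oxide dimerises, no hydroxyl may be free, and the N–O bond must later be cleaved without touching the alkyne.

21 from 19, 19 from 18, and 18 from 17 and 10: the C4a=C4 double bond is cut (Wittig), and the C8a oxime is traced back to a primary alcohol. The chain becomes a 5-O-aryl-D-glucose and a five-carbon phosphonium salt that carries C4, C3, C2 and the phenylethyl group. The olefination must work on a lactol with free hydroxyls, and the primary silyl ether of 19 must be oxidised selectively.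

17 from 15: only the oxidation level at C8a and the acetal at C4a change. This returns the chain to a bicyclic lactone in which C8 is alpha to a carbonyl.

15 from 14 and 6: the C8–O(aryl) bond is cut. In the lactone C8 is alpha to C=O, so the hard ether bond becomes an SN2 displacement by the phenol with clean inversion, and the dimer splits into a chromone phenol and a sugar lactone. The forward step must deliver the nucleophile to the concave face. 14 comes from 11 by a first inversion at the same carbon, so the two inversions together give the D-gluco ether.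

6 from 3 and 4, 3 from 2, 2 from 1: O1–C2 and C3–C4 of the aromatic chromone are cut (cyclodehydration, Claisen condensation), then the acetyl C–C bond (Friedel–Crafts). The phenol that later forms the ether must be masked during the condensation and freed in the same acid step.

10 from 8, and 8 from 7: the C–P bond and the C–C bond to formaldehyde are cut.

## Other disconnections considered

Alternative 1: cut the C8–O(aryl) bond between two finished chromones, as in the presumed biosynthesis. The forward key step is opening of the 7,8-epoxide A1 at C8 by phenol 6. This is the first plan that comes to mind, but an SN2 opening is anti and would give the 7,8-trans ether A2, the C7 epimer of the target. Reaching the cis ether this way needs displacement with inversion on the all-trans alcohol A3, at a carbon flanked by the pyranone and an oxygenated carbon, where elimination toward an aromatic chromone is an obvious competitor. In either case A1 or A3 still has to be made with four stereocentres, so the cut moves the difficulty without reducing it.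

Alternative 2: buy C7 and C8 as (1S,2S)-3-bromocyclohexa-3,5-diene-1,2-diol, whose brominated carbon maps onto C8a. Photooxygenation of its acetonide would lead to enone A4, and an intermolecular nitrile oxide cycloaddition to the C4a=C5 bond followed by pyranone closure would lead to tetrol A5. The core is short, but the ether must then be made with retention at O8, that is with an aryl electrophile such as boronic acid A6 under Cu(OAc)2. Nothing in A5 secures the choice of O8 over O7 within the cis-diol, or over O5 and O6, and the regiochemistry of an intermolecular cycloaddition to A4 is not enforced by a tether. The chosen plan makes the ether by SN2 alpha to a lactone carbonyl and fixes the regiochemistry of the cycloaddition by ring size.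

Alternative 3: keep the glucuronic acid mapping but close both rings of unit A in one base-mediated operation from lactone ynone A7. A C4a enolate would attack the lactone carbonyl C8a (Dieckmann) and the resulting enolate oxygen would add to the ynone. This is the most economical on paper, but the C4a enolate has the C5 oxygen in the beta position (E1cB loss if protected; 6-endo capture of the ynone by the wrong oxygen if free). C8–H alpha to the lactone is exposed to the strong base, and making A7 requires deoxygenation and homologation at C4a. The cycloaddition uses both sugar termini at their native aldehyde level under near-neutral conditions.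

Key step: step 12

## Route

Step 1
Reactants: 1 2-methoxybenzene-1,4-diol
Product: 2 1-(2,5-dihydroxy-4-methoxyphenyl)ethan-1-one
Conditions: AcOH, BF3·OEt2, 90 °C
Reagents that add atoms: acetic acid, CC(O)=O
Why: Friedel–Crafts acylation should occur at the position ortho to one hydroxyl and para to the methoxy group, the most activated and least hindered site.

Step 2
Reactants: 2 1-(2,5-dihydroxy-4-methoxyphenyl)ethan-1-one
Product: 3 1-[2-hydroxy-4-methoxy-5-(methoxymethoxy)phenyl]ethan-1-one
Conditions: MOMCl, i-Pr2NEt, CH2Cl2, 0 °C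
Reagents that add atoms: chloromethyl methyl ether, COCCl
Why: The 2-hydroxyl is hydrogen-bonded to the acetyl group and poorly nucleophilic, so alkylation should take the 5-hydroxyl, the future ether oxygen.

Step 3
Reactants: 3 1-[2-hydroxy-4-methoxy-5-(methoxymethoxy)phenyl]ethan-1-one; 4 ethyl 3-phenylpropanoate
Product: 6 6-hydroxy-7-methoxy-2-(2-phenylethyl)-4H-chromen-4-one, via aryl diketone 5 (not isolated)
Conditions: NaH, THF, 65 °C; then conc. HCl, MeOH, 65 °C
Reagents that add atoms: none
Why: Claisen condensation of the acetophenone dianion with the ester gives the 1,3-diketone. Acid then cyclodehydrates it to the chromone and removes the acetal protecting group in the same operation.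

Step 4
Reactants: 7 4-phenylbut-1-yne
Product: 8 5-phenylpent-2-yn-1-ol
Conditions: n-BuLi, THF, −78 °C; (CH2O)n, −78 to 23 °C; aq. NH4Cl
Reagents that add atoms: formaldehyde (as paraformaldehyde), C=O
Why: Addition of a lithium acetylide to formaldehyde is the standard route to a primary propargylic alcohol.

Step 5
Reactants: 8 5-phenylpent-2-yn-1-ol
Product: 10 triphenyl(5-phenylpent-2-yn-1-yl)phosphonium bromide, via propargylic bromide 9 (not isolated)
Conditions: CBr4, PPh3, CH2Cl2, 0 °C; then PPh3, toluene, 80 °C
Reagents that add atoms: carbon tetrabromide, BrC(Br)(Br)Br; triphenylphosphine, c1ccc(cc1)P(c1ccccc1)c1ccccc1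
Why: Appel bromination followed by quaternisation of the primary propargylic bromide should give the semi-stabilised Wittig salt that carries C4, C3, C2 and the side chain of unit A.

Step 6
Reactants: 11 1,2-O-isopropylidene-α-D-glucofuranurono-6,3-lactone
Product: 14 1,2-O-isopropylidene-β-L-idofuranurono-6,3-lactone, via D-gluco triflate 12 (not isolated), via L-ido trifluoroacetate 13 (not isolated)
Conditions: Tf2O, pyridine, CH2Cl2, −20 °C; then CF3CO2Na, DMF, 23 °C; then MeOH, 23 °C
Reagents that add atoms: sodium trifluoroacetate, [Na+].[O-]C(=O)C(F)(F)F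
Why: The triflate alpha to the lactone carbonyl should be displaced by trifluoroacetate from the open convex face with inversion (SN2), and methanol then cleaves the labile ester. This first inversion at the future C8 prepares the second one in step 7.

Step 7
Reactants: 14 1,2-O-isopropylidene-β-L-idofuranurono-6,3-lactone; 6 6-hydroxy-7-methoxy-2-(2-phenylethyl)-4H-chromen-4-one
Product: 15 5-O-Ar-1,2-O-isopropylidene-α-D-glucofuranurono-6,3-lactone
Conditions: PPh3, DIAD, THF, 0 to 23 °C
Reagents that add atoms: none
Why: Mitsunobu etherification of an alpha-hydroxy lactone by a phenol proceeds by SN2 at the carbonyl-activated carbon. The inversion returns the centre to the D-gluco configuration and sets C8 of the target with its aryl ether in place.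

Step 8
Reactants: 15 5-O-Ar-1,2-O-isopropylidene-α-D-glucofuranurono-6,3-lactone
Product: 17 5-O-Ar-D-glucofuranose (anomeric mixture), via acetonide diol 16 (not isolated)
Conditions: NaBH4, EtOH/THF, 0 °C; then TFA/H2O (9:1), 0 to 23 °C
Reagents that add atoms: none
Why: Borohydride should reduce the strained alpha-aryloxy lactone to the diol much faster than the vinylogous ester carbonyl of the chromone. Aqueous acid then hydrolyses the acetonide to the hemiacetal, which can only be a furanose because O5 is arylated; no stereocentre is touched.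

Step 9
Reactants: 17 5-O-Ar-D-glucofuranose (anomeric mixture); 10 triphenyl(5-phenylpent-2-yn-1-yl)phosphonium bromide
Product: 18 (2R,3S,4R,5S)-2-(Ar-oxy)-11-phenylundec-6-en-8-yne-1,3,4,5-tetrol (E/Z mixture)
Conditions: 10 (4 equiv), NaN(SiMe3)2, THF, −78 to 0 °C; then 17, THF/DMF, −40 to 23 °C
Reagents that add atoms: none
Why: Wittig olefination of a reducing sugar through its open aldehyde form. The semi-stabilised ylide is not quenched by the alkoxides, the aldehyde oxygen at C4a is removed as the phosphine oxide, and the alkene geometry is irrelevant because C4a and C4 become sp2 later.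

Step 10
Reactants: 18 (2R,3S,4R,5S)-2-(Ar-oxy)-11-phenylundec-6-en-8-yne-1,3,4,5-tetrol (E/Z mixture)
Product: 19 1,3,4,5-tetrakis-O-TES ether of 18
Conditions: Et3SiCl, imidazole, DMF, 0 to 23 °C
Reagents that add atoms: chlorotriethylsilane, CC[Si](Cl)(CC)CC
Why: Per-silylation masks O5, O6 and O7, which would otherwise trap the nitrile oxide of step 12 as a cyclic hydroximate. It also leaves one primary silyl ether that step 11 can address selectively.

Step 11
Reactants: 19 1,3,4,5-tetrakis-O-TES ether of 18
Product: 21 2-(Ar-oxy)-11-phenyl-3,4,5-tris(TES-oxy)undec-6-en-8-ynal oxime (configuration as in 19), via silyloxy aldehyde 20 (not isolated)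
Conditions: (COCl)2, DMSO, CH2Cl2, −78 to −40 °C; i-Pr2NEt, −78 to 0 °C; then NH2OH·HCl, pyridine, EtOH, 0 °C
Reagents that add atoms: hydroxylamine hydrochloride, Cl.NO
Why: Swern conditions cleave and oxidise a primary triethylsilyl ether directly while secondary ones survive at low temperature. The alpha-aryloxy aldehyde is configurationally labile at C8 and is therefore trapped at once as the oxime.

Step 12
Reactants: 21 2-(Ar-oxy)-11-phenyl-3,4,5-tris(TES-oxy)undec-6-en-8-ynal oxime (configuration as in 19)
Product: 23 7-(Ar-oxy)-3-(4-phenylbut-1-yn-1-yl)-4,5,6-tris(TES-oxy)-3,3a,4,5,6,7-hexahydro-2,1-benzisoxazole (mixture at C3 and C3a), via nitrile oxide 22 (not isolated)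
Conditions: aq. NaOCl, CH2Cl2, 0 to 23 °C, slow addition at high dilution (0.005 M)
Reagents that add atoms: none
Why: Hypochlorite converts the aldoxime through the hydroximoyl chloride into nitrile oxide 22, which adds in a concerted [3+2] cycloaddition across the C4a=C4 double bond, forming the C8a–C4a bond and the O–C4 bond. The closest known reaction type is the intramolecular nitrile oxide–alkene cycloaddition of carbohydrate-derived alkenyl oximes to cyclohexane-fused isoxazolines. Ring A closes as a six-membered carbocycle in the fused mode, because the four-atom tether C8–C7–C6–C5 lets the dipole carbon reach only the proximal alkene carbon, and the isoxazoline closes as the five-membered ring of the cycloaddition. The alternative orientation would need a bridged seven-membered ring, and addition to the alkyne an eight-membered one. The two new stereocentres (C4a and C4) are fixed relative to each other by the alkene geometry, but neither needs control since both become sp2 in step 14. The four stereocentres C5–C8 come unchanged from the sugar, and the conditions are not basic enough to enolise C8–H next to the nitrile oxide. The selectivity required is ring closure over dimerisation to the furoxan and over trapping by oxygen nucleophiles. It is secured by slow generation at high dilution, by the silyl ethers on O5, O6 and O7, and by conjugation of the alkene with the alkyne, which lowers its LUMO.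

Step 13
Reactants: 23 7-(Ar-oxy)-3-(4-phenylbut-1-yn-1-yl)-4,5,6-tris(TES-oxy)-3,3a,4,5,6,7-hexahydro-2,1-benzisoxazole (mixture at C3 and C3a)
Product: 24 6-(Ar-oxy)-2-(1-hydroxy-5-phenylpent-2-yn-1-yl)-3,4,5-tris(TES-oxy)cyclohexan-1-one
Conditions: Mo(CO)6, MeCN/H2O (10:1), 80 °C
Reagents that add atoms: water, O
Why: Reductive N–O cleavage of an isoxazoline by Mo(CO)6 gives the beta-hydroxy imine, which hydrolyses in the wet medium to the beta-hydroxy ketone. The alkyne and the silyl ethers should survive these near-neutral conditions, which also limit enolisation toward C8.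

Step 14
Reactants: 24 6-(Ar-oxy)-2-(1-hydroxy-5-phenylpent-2-yn-1-yl)-3,4,5-tris(TES-oxy)cyclohexan-1-one
Product: 26 5,6,7-tris-O-TES ether of the target, via ynedione 25 (not isolated)
Conditions: MnO2, CH2Cl2, 23 °C; then Et2NH (0.2 equiv), EtOH, 23 °C
Reagents that add atoms: none
Why: MnO2 oxidises only the propargylic alcohol, and the resulting 2-alkynoyl ketone enolises between C8a and C4, which also shields C8–H. The amine adds reversibly to the ynone and the C8a enol oxygen closes 6-endo with loss of the amine to the aromatic 4-pyranone, as in the cyclisation of o-hydroxyaryl ynones to chromones.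

Step 15
Reactants: 26 5,6,7-tris-O-TES ether of the target
Product: 27 (5S,6R,7S,8S)-5,6,7-trihydroxy-8-(Ar-oxy)-2-(2-phenylethyl)-5,6,7,8-tetrahydro-4H-chromen-4-one (target)
Conditions: HF·pyridine, pyridine, THF, 0 °C
Reagents that add atoms: none
Why: Buffered fluoride removes the three silyl ethers without the base that would deprotonate C8 or the strong acid that would ionise the allylic C5–O and C8–O bonds.

## Compound list

1 | 2-methoxybenzene-1,4-diol | COc1cc(O)ccc1O | starting material
2 | 1-(2,5-dihydroxy-4-methoxyphenyl)ethan-1-one | CC(=O)c1cc(O)c(OC)cc1O | intermediate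
3 | 1-[2-hydroxy-4-methoxy-5-(methoxymethoxy)phenyl]ethan-1-one | CC(=O)c1cc(OCOC)c(OC)cc1O | intermediate
4 | ethyl 3-phenylpropanoate | CCOC(=O)CCc1ccccc1 | starting material
5 | 1-[2-hydroxy-4-methoxy-5-(methoxymethoxy)phenyl]-5-phenylpentane-1,3-dione | COCOc1cc(C(=O)CC(=O)CCc2ccccc2)c(O)cc1OC | intermediate
6 | 6-hydroxy-7-methoxy-2-(2-phenylethyl)-4H-chromen-4-one | COc1cc2oc(CCc3ccccc3)cc(=O)c2cc1O | intermediate
7 | 4-phenylbut-1-yne | C#CCCc1ccccc1 | starting material
8 | 5-phenylpent-2-yn-1-ol | OCC#CCCc1ccccc1 | intermediate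
9 | (5-bromopent-3-yn-1-yl)benzene | BrCC#CCCc1ccccc1 | intermediate
10 | triphenyl(5-phenylpent-2-yn-1-yl)phosphonium bromide | [Br-].C(C#CCCc1ccccc1)[P+](c1ccccc1)(c1ccccc1)c1ccccc1 | intermediate
11 | 1,2-O-isopropylidene-α-D-glucofuranurono-6,3-lactone | CC1(C)O[C@H]2O[C@@H]3[C@H](O)C(=O)O[C@@H]3[C@H]2O1 | starting material
12 | 1,2-O-isopropylidene-5-O-trifluoromethanesulfonyl-α-D-glucofuranurono-6,3-lactone | CC1(C)O[C@H]2O[C@@H]3[C@H](OS(=O)(=O)C(F)(F)F)C(=O)O[C@@H]3[C@H]2O1 | intermediate
13 | 1,2-O-isopropylidene-5-O-trifluoroacetyl-β-L-idofuranurono-6,3-lactone | CC1(C)O[C@H]2O[C@@H]3[C@@H](OC(=O)C(F)(F)F)C(=O)O[C@@H]3[C@H]2O1 | intermediate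
14 | 1,2-O-isopropylidene-β-L-idofuranurono-6,3-lactone | CC1(C)O[C@H]2O[C@@H]3[C@@H](O)C(=O)O[C@@H]3[C@H]2O1 | intermediate
15 | 5-O-Ar-1,2-O-isopropylidene-α-D-glucofuranurono-6,3-lactone | CC1(C)O[C@H]2O[C@@H]3[C@H](Oc4cc5c(cc4OC)oc(CCc4ccccc4)cc5=O)C(=O)O[C@@H]3[C@H]2O1 | intermediate
16 | 5-O-Ar-1,2-O-isopropylidene-α-D-glucofuranose | CC1(C)O[C@H]2O[C@H]([C@@H](CO)Oc3cc4c(cc3OC)oc(CCc3ccccc3)cc4=O)[C@H](O)[C@H]2O1 | intermediate
17 | 5-O-Ar-D-glucofuranose (anomeric mixture) | OC1O[C@H]([C@@H](CO)Oc2cc3c(cc2OC)oc(CCc2ccccc2)cc3=O)[C@H](O)[C@H]1O | intermediate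
18 | (2R,3S,4R,5S)-2-(Ar-oxy)-11-phenylundec-6-en-8-yne-1,3,4,5-tetrol (E/Z mixture) | OC[C@@H](Oc1cc2c(cc1OC)oc(CCc1ccccc1)cc2=O)[C@@H](O)[C@H](O)[C@@H](O)C=CC#CCCc1ccccc1 | intermediate
19 | 1,3,4,5-tetrakis-O-TES ether of 18 | CC[Si](CC)(CC)OC[C@@H](Oc1cc2c(cc1OC)oc(CCc1ccccc1)cc2=O)[C@@H](O[Si](CC)(CC)CC)[C@H](O[Si](CC)(CC)CC)[C@@H](O[Si](CC)(CC)CC)C=CC#CCCc1ccccc1 | intermediate
20 | 2-(Ar-oxy)-11-phenyl-3,4,5-tris(TES-oxy)undec-6-en-8-ynal (configuration as in 19) | O=C[C@@H](Oc1cc2c(cc1OC)oc(CCc1ccccc1)cc2=O)[C@@H](O[Si](CC)(CC)CC)[C@H](O[Si](CC)(CC)CC)[C@@H](O[Si](CC)(CC)CC)C=CC#CCCc1ccccc1 | intermediate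
21 | oxime of 20 (E/Z at C=N and C=C) | ON=C[C@@H](Oc1cc2c(cc1OC)oc(CCc1ccccc1)cc2=O)[C@@H](O[Si](CC)(CC)CC)[C@H](O[Si](CC)(CC)CC)[C@@H](O[Si](CC)(CC)CC)C=CC#CCCc1ccccc1 | intermediate
22 | nitrile oxide derived from 21 | [O-][N+]#C[C@@H](Oc1cc2c(cc1OC)oc(CCc1ccccc1)cc2=O)[C@@H](O[Si](CC)(CC)CC)[C@H](O[Si](CC)(CC)CC)[C@@H](O[Si](CC)(CC)CC)C=CC#CCCc1ccccc1 | intermediate
23 | 7-(Ar-oxy)-3-(4-phenylbut-1-yn-1-yl)-4,5,6-tris(TES-oxy)-3,3a,4,5,6,7-hexahydro-2,1-benzisoxazole (D-gluco tetrad at C4–C7, mixture at C3 and C3a) | N1=C2[C@@H](Oc3cc4c(cc3OC)oc(CCc3ccccc3)cc4=O)[C@@H](O[Si](CC)(CC)CC)[C@H](O[Si](CC)(CC)CC)[C@@H](O[Si](CC)(CC)CC)C2C(O1)C#CCCc1ccccc1 | intermediate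
24 | 6-(Ar-oxy)-2-(1-hydroxy-5-phenylpent-2-yn-1-yl)-3,4,5-tris(TES-oxy)cyclohexan-1-one (mixture at C2 and the carbinol) | O=C1[C@@H](Oc2cc3c(cc2OC)oc(CCc2ccccc2)cc3=O)[C@@H](O[Si](CC)(CC)CC)[C@H](O[Si](CC)(CC)CC)[C@@H](O[Si](CC)(CC)CC)C1C(O)C#CCCc1ccccc1 | intermediate
25 | 6-(Ar-oxy)-2-(5-phenylpent-2-ynoyl)-3,4,5-tris(TES-oxy)cyclohexan-1-one (drawn as the diketone, present as its enol) | O=C1[C@@H](Oc2cc3c(cc2OC)oc(CCc2ccccc2)cc3=O)[C@@H](O[Si](CC)(CC)CC)[C@H](O[Si](CC)(CC)CC)[C@@H](O[Si](CC)(CC)CC)C1C(=O)C#CCCc1ccccc1 | intermediate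
26 | (5S,6R,7R,8S)-8-(Ar-oxy)-2-(2-phenylethyl)-5,6,7-tris(TES-oxy)-5,6,7,8-tetrahydro-4H-chromen-4-one | COc1cc2oc(CCc3ccccc3)cc(=O)c2cc1O[C@@H]1c2oc(CCc3ccccc3)cc(=O)c2[C@H](O[Si](CC)(CC)CC)[C@@H](O[Si](CC)(CC)CC)[C@@H]1O[Si](CC)(CC)CC | intermediate
27 | (5S,6R,7S,8S)-5,6,7-trihydroxy-8-{[7-methoxy-4-oxo-2-(2-phenylethyl)-4H-chromen-6-yl]oxy}-2-(2-phenylethyl)-5,6,7,8-tetrahydro-4H-chromen-4-one | COc1cc2oc(CCc3ccccc3)cc(=O)c2cc1O[C@@H]1c2oc(CCc3ccccc3)cc(=O)c2[C@H](O)[C@@H](O)[C@@H]1O | target

## Step count and least certain steps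

Total step count: 15. Longest linear sequence: 12 steps (steps 1–3 and 7–15); the sugar branch from 11 is 10 steps and the phosphonium branch from 7 is 9 steps.

Step 12 (key step). The most likely failure is dimerisation of the nitrile oxide to the furoxan, because closure of a six-membered ring onto a 1,2-disubstituted alkene next to a bulky silyloxy group may be slow. Chlorination of the electron-rich aryl ether by hypochlorite is a second possibility. Fallback: start from 21 and use no oxidant. Heating in toluene at 110 °C should give the NH-nitrone tautomer, which undergoes intramolecular oxime–olefin cycloaddition to the N-unsubstituted isoxazolidine F1. N-chlorination with N-chlorosuccinimide and dehydrochlorination with DBU would then return to the route at 23.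

Step 9. The likely failure is base-induced degradation of the free aldose before olefination (epimerisation at the carbon next to the aldehyde, beta-elimination of the C6 oxygen), together with slow ring opening of the lactol. Fallback: start from 17 and avoid basic ylides. Takai olefination (CrCl2, CHI3, THF) would give the (E)-vinyl iodide tetrol F3, and Sonogashira coupling with 7 (Pd(PPh3)4, CuI, Et3N) would return at 18.

Step 11. The likely failures are loss of a secondary silyl group under the activated sulfoxide, and epimerisation at C8 of the alpha-aryloxy aldehyde before the oxime forms. Fallback: start from 18 and oxidise before protecting. TEMPO with PhI(OAc)2 should oxidise the primary alcohol to the cyclic hemiacetal F4, which is not enolisable, and hydroxylamine would open it to the oxime triol F5. Exhaustive silylation (Et3SiCl, imidazole) would give the O-silyl oxime F6, and brief methanolysis of the labile N–O–Si bond would return at 21.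

Step 7. The likely failure is slow displacement, because the phenoxide must enter on the concave face of the bicyclic lactone; this leaves time for elimination through the lactone enolate and opening of the furanose ring. Fallback: start from 14 and separate activation from substitution. The isolated L-ido triflate F2 (Tf2O, pyridine) would be treated with the pre-formed caesium phenoxide of 6 (Cs2CO3, MeCN, 0 °C), a small nucleophile without the bulky phosphonium leaving group, to return at 15.

Step 14. The likely failure is closure in the 5-exo mode to an alkylidene furanone; the amine could also epimerise C8 through the extended enolate. Fallback: start from 24 and use an electrophile-driven closure. After MnO2 oxidation, I2 with NaHCO3 in MeCN should activate the alkyne as the iodonium ion and force 6-endo attack of the enol oxygen to the 3-iodo-4-pyranone F7. Reductive deiodination (Pd(OAc)2, PPh3, HCO2Na, DMF) would return at 26.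

## Further compounds

F1 | step 12 | 7-(Ar-oxy)-3-(4-phenylbut-1-yn-1-yl)-4,5,6-tris(TES-oxy)octahydro-2,1-benzisoxazole (N–H isoxazolidine, mixture at C3, C3a and C7a) | N1C2[C@@H](Oc3cc4c(cc3OC)oc(CCc3ccccc3)cc4=O)[C@@H](O[Si](CC)(CC)CC)[C@H](O[Si](CC)(CC)CC)[C@@H](O[Si](CC)(CC)CC)C2C(O1)C#CCCc1ccccc1
F2 | step 7 | 1,2-O-isopropylidene-5-O-trifluoromethanesulfonyl-β-L-idofuranurono-6,3-lactone | CC1(C)O[C@H]2O[C@@H]3[C@@H](OS(=O)(=O)C(F)(F)F)C(=O)O[C@@H]3[C@H]2O1
F3 | step 9 | (2R,3S,4R,5S,6E)-2-(Ar-oxy)-7-iodohept-6-ene-1,3,4,5-tetrol | OC[C@@H](Oc1cc2c(cc1OC)oc(CCc1ccccc1)cc2=O)[C@@H](O)[C@H](O)[C@@H](O)/C=C/I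
F4 | step 11 | five-membered cyclic hemiacetal of the C8a aldehyde with O6 (4-(Ar-oxy)-3-hydroxy-5-(1-hydroxy-7-phenylhept-2-en-4-yn-1-yl)oxolan-2-ol, D-gluco configuration) | OC1O[C@H]([C@@H](O)C=CC#CCCc2ccccc2)[C@H](O)[C@@H]1Oc2cc3c(cc2OC)oc(CCc2ccccc2)cc3=O
F5 | step 11 | 2-(Ar-oxy)-3,4,5-trihydroxy-11-phenylundec-6-en-8-ynal oxime (configuration as in 18) | ON=C[C@@H](Oc1cc2c(cc1OC)oc(CCc1ccccc1)cc2=O)[C@@H](O)[C@H](O)[C@@H](O)C=CC#CCCc1ccccc1
F6 | step 11 | O-TES oxime of 2-(Ar-oxy)-11-phenyl-3,4,5-tris(TES-oxy)undec-6-en-8-ynal | CC[Si](CC)(CC)ON=C[C@@H](Oc1cc2c(cc1OC)oc(CCc1ccccc1)cc2=O)[C@@H](O[Si](CC)(CC)CC)[C@H](O[Si](CC)(CC)CC)[C@@H](O[Si](CC)(CC)CC)C=CC#CCCc1ccccc1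
F7 | step 14 | (5S,6R,7R,8S)-8-(Ar-oxy)-3-iodo-2-(2-phenylethyl)-5,6,7-tris(TES-oxy)-5,6,7,8-tetrahydro-4H-chromen-4-one | COc1cc2oc(CCc3ccccc3)cc(=O)c2cc1O[C@@H]1c2oc(CCc3ccccc3)c(I)c(=O)c2[C@H](O[Si](CC)(CC)CC)[C@@H](O[Si](CC)(CC)CC)[C@@H]1O[Si](CC)(CC)CC
A1 | alternative 1 | (5S,6R)-7β,8β-epoxy-5,6-dihydroxy-2-(2-phenylethyl)-5,6,7,8-tetrahydro-4H-chromen-4-one | O[C@@H]1[C@@H](O)[C@H]2O[C@H]2c2oc(CCc3ccccc3)cc(=O)c12
A2 | alternative 1 | C7 epimer of the target (7,8-trans ether) | COc1cc2oc(CCc3ccccc3)cc(=O)c2cc1O[C@@H]1c2oc(CCc3ccccc3)cc(=O)c2[C@H](O)[C@@H](O)[C@H]1O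
A3 | alternative 1 | all-trans 5,6,7,8-tetrahydroxy-2-(2-phenylethyl)-5,6,7,8-tetrahydro-4H-chromen-4-one (8β-OH) | O[C@H]1c2oc(CCc3ccccc3)cc(=O)c2[C@H](O)[C@@H](O)[C@@H]1O
A4 | alternative 2 | 4-hydroxy-5,6-(isopropylidenedioxy)cyclohex-2-en-1-one (target locants: C8a ketone, 6β-OH, 7α,8α-acetonide) | O=C1C=C[C@@H](O)[C@@H]2OC(C)(C)O[C@H]12
A5 | alternative 2 | (5S,6R,7S,8S)-5,6,7,8-tetrahydroxy-2-(2-phenylethyl)-5,6,7,8-tetrahydro-4H-chromen-4-one | O[C@@H]1c2oc(CCc3ccccc3)cc(=O)c2[C@H](O)[C@@H](O)[C@@H]1O
A6 | alternative 2 | [7-methoxy-4-oxo-2-(2-phenylethyl)-4H-chromen-6-yl]boronic acid | COc1cc2oc(CCc3ccccc3)cc(=O)c2cc1B(O)O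
A7 | alternative 3 | 3-(Ar-oxy)-4-hydroxy-5-(1-hydroxy-3-oxo-7-phenylhept-4-yn-1-yl)oxolan-2-one (D-gluco configuration) | O=C1O[C@H]([C@@H](O)CC(=O)C#CCCc2ccccc2)[C@H](O)[C@@H]1Oc2cc3c(cc2OC)oc(CCc2ccccc2)cc3=O
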